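- A one-step world spends one nucleophile per electrophile, so a charge of 1.10 equivalents finishes there. The epsilon run, which is this flask so far, has 42.3% reacted at 30.0 min and is slowing.

| flask | electrophile | nucleophile | remark | time |
|---|---|---|---|---|
| epsilon | 0.10 M | 0.11 M | the very flask that is asked about, followed so far |  |
| alpha | 0.067 M | 0.11 M | run made earlier |  |
| flask | 0.10 M | 0.110 M |  | 80 min |

- epsilon (time / min: electrophile / %, target / %): 2.50: 89.6, 6.8; 4.00: 85.1, 11.7; 6.00: 78.0, 10.9; 10.0: 70.7, 13.2; 15.0: 65.0, 15.4; 20.0: 63.7, 14.4; 30.0: 57.7, 15.1
- alpha (time / min: electrophile / %, target / %): 3.00: 86.2, 7.2; 8.00: 75.8, 15.6; 15.0: 60.6, 13.7; 25.0: 52.1, 11.6; 30.0: 49.8, 14.0; 40.0: 46.0, 12.7; 60.0: 37.1, 10.2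

(each reading ± 1 percentage point)

- part of the electrophile that has reacted at 80 min
- share of the unused nucleophile that is free and not bound as protonated nucleophile, at 80 min

- the earlier runs do not show how much of nucleophile is bound; that part of a forecast is a guess

- My reckoning uses the nucleophile cost, nucleophile spent per electrophile reacted: one for each reacted electrophile, plus, I assume, a second for each no longer seen as target.
- The last alpha reading, the furthest advanced, gives 1.84; the last epsilon reading gives 1.64. I freeze the alpha value, scatter and all.
- The reach, charged nucleophile over cost times charged electrophile, is then 59.9% for this flask, which makes the nucleophile the limiting reagent.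
- I put the part reacted at 80 min between 42.3% and that reach. Your forecast of 52% reacted lies there, on your ground that “each substitution consumes one and its released acid ties up another”; your second nucleophile goes to the acid, where mine goes to lost target. Your 10% free is a guess, and I have no better one.
- This flask gives 52.9% reacted and 45.1% free. Up to 40.0 min, electrophile fell to 55.5% and over-reaction product rose to 31.2%, while target stood at 13.4%. By 80 min, by-product carried off had reached 0.0419 M and protonated nucleophile had dropped to 0.00887 M, beside 0.00728 M free nucleophile. Left to 800 min, this flask stands at 60.2% reacted, against the reach of 59.9%, which was reckoned from a single scattered reading.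

    electrophile + nucleophile → acid set free + target (k = 0.450 M⁻¹ min⁻¹)
    nucleophile + acid set free ⇌ protonated nucleophile, settled at all times (K = 550 M⁻¹)
    acid set free → by-product carried off (k = 0.200 min⁻¹)
    nucleophile + target → over-reaction product (k = 2.10 M⁻¹ min⁻¹)

- With 0.28 M nucleophile in a neighbour flask, the same cost gives a reach of 152%, so the reckoning makes electrophile the limiting reagent there. That neighbour flask has 92.3% reacted at 80 min, with 90.3% as over-reaction product.

Readings and results come from a simulation on assumed constants; the scatter is artificial.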